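We work in a closed, stirred flask at constant temperature, where by the proposed steps a small charge of free catalyst picks up substrate to give catalyst intermediate A, A takes up reagent to give catalyst intermediate B, B loses released group to give catalyst intermediate C, and C hands over product and frees the catalyst, while added ligand can hold catalyst as idle complex.

| flask | substrate | reagent | free catalyst | added ligand | temperature | remark | time |
|---|---|---|---|---|---|---|---|
| Saturday's | 0.039 M | 0.018 M | 0.19 mM | 0.22 mM | −10 °C | run made earlier |  |
| Friday's | 0.039 M | 0.058 M | 0.19 mM | 0.22 mM | 20 °C | run made earlier |  |
| Tuesday's | 0.082 M | 0.0234 M | 0.19 mM | 0.22 mM | −10 °C | run made earlier |  |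
| south-west | 0.025 M | 0.0234 M | 0.19 mM | 0.12 mM | 25 °C |  | 4.0 min |
| east | 0.039 M | 0.0150 M | 0.40 mM | 0.22 mM | −5 °C |  | 4.0 min |
| south | 0.15 M | 0.0234 M | 0.40 mM | 0.22 mM | 25 °C |  | 4.0 min |
| north | 0.080 M | 0.0234 M | 0.19 mM | 0.22 mM | 25 °C |  | 4.0 min |
| west | 0.039 M | 0.0400 M | 0.19 mM | 0.22 mM | 45 °C |  | 4.0 min |
| north-east | 0.039 M | 0.0234 M | 0.19 mM | 0.22 mM | 25 °C |  | 4.0 min |

Saturday's run (percent of the substrate charged)

| time / min | product / % | substrate / % |
|---|---|---|
| 2.50 | 1.1 | 98.4 |
| 5.00 | 2.6 | 97.4 |
| 8.00 | 2.6 | 95.9 |
| 12.0 | 4.7 | 94.1 |

Friday's run (percent of the substrate charged)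

| time / s | product / % | substrate / % |
|---|---|---|
| 25.0 | 3.7 | 95.6 |
| 50.0 | 8.4 | 91.6 |
| 80.0 | 13.0 | 85.8 |
| 90.0 | 15.1 | 86.2 |
| 120 | 17.9 | 81.3 |

Tuesday's run (percent of the substrate charged)

| time / min | product / % | substrate / % |
|---|---|---|
| 1.00 | 0 | 99.8 |
| 3.00 | 0 | 98.8 |
| 6.00 | 0.8 | 99.2 |
| 8.00 | 1.1 | 97.6 |
| 12.0 | 1.9 | 97.0 |

(standard deviation of a reading: 0.5 percentage points)

1. ranking by amount of product, in percent of the substrate charged, from high to low, at 4.0 min (south-west / east / south / north / west / north-east)
2. the amount of product, in percent of the substrate charged of the flask you put first, at 4.0 min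
3. the amount of product, in percent of the substrate charged of the flask you put last, at 4.0 min

- steps that have been proposed: catalyst intermediate B -> released group + catalyst intermediate C; free catalyst + added ligand <-> idle complex; catalyst intermediate C -> free catalyst + product; reagent + catalyst intermediate A -> catalyst intermediate B; substrate + free catalyst -> catalyst intermediate A
- no earlier run changes the charge of free catalyst; that part of a forecast is a guess
- no earlier run changes the charge of added ligand; that part of a forecast is a guess

We count turnovers. The catalyst charge in west is 0.487% of [substrate], so each catalyst must go round many times. In west the smaller charge, that of substrate, the limiting reagent by a narrow margin, divided by the catalyst charge gives 205, and this is what we carry: the turnover ceiling, limiting charge over catalyst charge.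

In the first instants the catalyst must load, and Tuesday's run shows 0% product at 3.00 min, which suggests a short lag within the scatter. For the middle of a run, Saturday's run has made 9.65 turnovers by 12.0 min and Tuesday's run 8.20 with twice the [substrate] and 0.0234 M rather than 0.018 M of reagent, which we read as a rate at −10 °C that does not rise with these two charges within the scatter. Saturday's run averages 0.804 /min and Friday's run 18.4 /min, and although their reagent charges differ too, we put the whole difference down to temperature, so these readings give an apparent activation energy of 66.9 kJ/mol. We carry that to 159 /min in west, where the ceiling comes at 1.29 min if the rate holds, earlier than the 4.0 min asked. Friday's run, the furthest advanced of the earlier runs, stops at 17.9%, so the thinning of both charges in west and the share of catalyst in idle complex there remain unread.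

In east the same reckoning gives 1.42 /min and 5.83% product, if rate follows the catalyst charge, which is a guess. In north-east, north and south one reagent charge meets a rising [substrate], so that charge allows at most 60.0%, 29.2% and 15.6% of product, and we expect percentages to fall in that order, though south also holds more catalyst.

The forecast ranks west > south-west > north-east > north > south > east, puts the top at 95% (85% to 100%) and the low at 5.5% (3.5% to 10%), and says: “West should nearly finish”. Our reckoning also takes west close to its ceiling.

    catalyst intermediate B → released group + catalyst intermediate C (k = 1.40 /s, Ea = 71.0 kJ/mol)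
    free catalyst + added ligand ⇌ idle complex (K = 35000 /M, k = 65.0 /M/s, Ea = 52.0 kJ/mol, ΔH = 6.00 kJ/mol)
    catalyst intermediate C → free catalyst + product (k = 2.30 /s, Ea = 74.0 kJ/mol)
    reagent + catalyst intermediate A → catalyst intermediate B (k = 86.0 /M/s, Ea = 51.0 kJ/mol)
    substrate + free catalyst → catalyst intermediate A (k = 60.0 /M/s, Ea = 39.0 kJ/mol)
    (constants at 25 °C)

The flasks give west > south-west > north-east > north > south > east, with west at 79.0% and east at 5.61%, so order and low stand as forecast while the top lies 16 percentage points under it. In west at 4.00 min the slowest mode of the whole flask has a half-life of 2.13 min, half of the time run, and the product counts 162 of the 205 turnovers, with 21% of the substrate left. A neighbour of west charged with 0.16 M of substrate has a ceiling of 211 turnovers on its reagent charge, and its 25.0% of product counts 210, with 75% of its substrate and 0.0193% of its reagent left.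

(Readings and results come from a simulation for an exercise, noise included.)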